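## Retrosynthetic overview

1. The two CO2H groups are carried as silyl-protected neopentyl CH2OH groups and oxidised last. The C11–C12 bond of the unit 2 side chain is cut (Negishi coupling) into alkylzinc fragment 2 (the 8(17)-methylidene ent-decalin) and (E)-alkenyl iodide fragment 1 (the 7-methylidene decalin plus the central cyclohexene).
2. Fragment 2 comes from the acyclic (2R,3R)-epoxy dienoate 28 in one cationic cascade: ring A closes by the C4–C5 bond, then ring B by the C9–C10 bond, ending in the C8=C17 methylidene.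
3. Enabling feature: in unit 2 the quaternary C4 of ring A (CH3 and oxidised C18) is flanked by C3 and C5, C5–C10 is the ring fusion, and C9 sits next to the exocyclic C8=C17. This array maps onto a C3–C4 oxirane with (E)-CH2OSi on C4, an (E)-C5=C10 alkene and a C8=C9 alkene carrying CH2SiMe3 on C8; release of oxirane strain drives C4–C5 formation.
4. Fragment 1: the central cyclohexene is closed by ring-closing metathesis after an enantioselective ester-enolate Claisen rearrangement that joins its two stereocentres. The allylic alcohol for this comes from levopimaric acid (ozonolysis of ring C, then the C8 carbonyl is traded for a C7 methylidene).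
5. Ring order: unit 1 decalin (chiral pool), then central cyclohexene (step 12); separately ring A then ring B of unit 2 (step 25); the ring systems are joined in step 30.

Key step: step 25

## Remarks before the steps

- Assumption: levopimaric acid (abieta-8(14),12-dien-18-oic acid, a resin acid of pine oleoresin) is taken as a purchasable starting material.
- Assumption: the (4S,5S)-diazaborolidine of step 11 is taken to deliver the (2S,3S) acid 13; if its sense of induction were the opposite, its mirror image would be used in the same step.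
- Notation: atom numbers are labdane/abietane numbers of the decalin concerned. Unit 1 is the 7-methylidene decalin, unit 2 the 8(17)-methylidene decalin. TBDPS = tert-butyldiphenylsilyl.
- D1CH2– is the unit 1 bicycle with its C11 methylene: the trans-decalin of 1 (C4, C5, C9, C10 as in 1) carrying 4-CH2OTBDPS, 4-CH3, 10-CH3 and 7-methylidene, bonded through C9–CH2.
- In unit 2 compounds ("ent series") the 10-CH3 and the axial 4-CH3 are cis, H-5 is trans to 10-CH3, and the C9 substituent and C18 are equatorial.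

## Route

Step 1
Reactants: 1 levopimaric acid
Product: 2 levopimarol
Conditions: LiAlH4, THF, 0 °C → 65 °C
Reagents that add atoms: none
Why: LiAlH4 reduction of the carboxylic acid to the neopentyl alcohol touches neither the diene nor C4, C5, C9 or C10, and carrying C18 at the alcohol level avoids a hindered ester hydrolysis at the end.

Step 2
Reactants: 2 levopimarol
Product: 3 18-O-TBDPS-levopimarol
Conditions: t-BuPh2SiCl, imidazole, DMAP (cat.), DMF, 40 °C
Reagents that add atoms: tert-butyl(chloro)diphenylsilane, CC(C)(C)[Si](Cl)(c1ccccc1)c1ccccc1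
Why: Silyl ether protection of the primary alcohol with a group that should last until the fluoride treatment of step 31.

Step 3
Reactants: 3 18-O-TBDPS-levopimarol
Product: 4 18-(TBDPS-oxy)-8-oxo-13,14,15,16,17-pentanorlabdan-12-al
Conditions: O3, pyridine (3 equiv), CH2Cl2, −78 °C
Reagents that add atoms: ozone, [O-][O+]=O
Why: Ozonolysis of both double bonds of the homoannular diene (C8=C14 and C12=C13), with pyridine turning the carbonyl oxides directly into carbonyls, should excise C13–C17 and leave the C8 ketone and C12 aldehyde; C9 already holds its side chain in the more stable equatorial position.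

Step 4
Reactants: 4 18-(TBDPS-oxy)-8-oxo-13,14,15,16,17-pentanorlabdan-12-al
Product: 5 ethyl (12E)-18-(TBDPS-oxy)-8-oxo-15,17-dinorlabd-12-en-14-oate
Conditions: Ph3P=C(CH3)CO2Et, CH2Cl2, 25 °C
Reagents that add atoms: ethyl 2-(triphenyl-λ5-phosphanylidene)propanoate, CCOC(=O)C(C)=P(c1ccccc1)(c1ccccc1)c1ccccc1
Why: Wittig olefination with a stabilised ylide should react only at the aldehyde (the C8 ketone is hindered) and give the (E)-trisubstituted enoate.

Step 5
Reactants: 5 ethyl (12E)-18-(TBDPS-oxy)-8-oxo-15,17-dinorlabd-12-en-14-oate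
Product: 6 ethyl (12E)-18-(TBDPS-oxy)-7-methylidene-8-oxo-15,17-dinorlabd-12-en-14-oate
Conditions: (CH2O)n, N-methylanilinium trifluoroacetate, THF, 65 °C
Reagents that add atoms: formaldehyde (as paraformaldehyde), C=O
Why: Mannich-type α-methylenation of the ketone (aminomethylation then elimination) can give an enone only at C7, the one α-carbon with two hydrogens.

Step 6
Reactants: 6 ethyl (12E)-18-(TBDPS-oxy)-7-methylidene-8-oxo-15,17-dinorlabd-12-en-14-oate
Product: 7 ethyl (12E)-18-(TBDPS-oxy)-8-hydroxy-7-methylidene-15,17-dinorlabd-12-en-14-oate (C8 epimers)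
Conditions: NaBH4, CeCl3·7H2O, MeOH, −78 °C → 0 °C
Reagents that add atoms: none
Why: Luche 1,2-reduction of the exocyclic enone should give the allylic alcohol and leave the enoate alone; the new C8 centre is removed again in step 8, so its configuration does not matter.

Step 7
Reactants: 7 ethyl (12E)-18-(TBDPS-oxy)-8-hydroxy-7-methylidene-15,17-dinorlabd-12-en-14-oate (C8 epimers)
Product: 8 ethyl (12E)-18-(TBDPS-oxy)-8-(methoxycarbonyloxy)-7-methylidene-15,17-dinorlabd-12-en-14-oate (C8 epimers)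
Conditions: ClCO2Me, pyridine, DMAP (cat.), CH2Cl2, 0 °C
Reagents that add atoms: methyl chloroformate, COC(=O)Cl
Why: Acylation of the secondary allylic alcohol gives the carbonate leaving group for the palladium step.

Step 8
Reactants: 8 ethyl (12E)-18-(TBDPS-oxy)-8-(methoxycarbonyloxy)-7-methylidene-15,17-dinorlabd-12-en-14-oate (C8 epimers)
Product: 9 ethyl (12E)-18-(TBDPS-oxy)-7-methylidene-15,17-dinorlabd-12-en-14-oate
Conditions: Pd(OAc)2 (5 mol %), n-Bu3P (20 mol %), HCO2H, Et3N, THF, 60 °C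
Reagents that add atoms: none
Why: Palladium-catalysed formate hydrogenolysis of the allylic carbonate (Tsuji–Trost manifold) should deliver hydride to the more substituted allyl terminus C8, so the exocyclic C7 methylidene is kept and C8 becomes CH2.

Step 9
Reactants: 9 ethyl (12E)-18-(TBDPS-oxy)-7-methylidene-15,17-dinorlabd-12-en-14-oate
Product: 10 (12E)-18-(TBDPS-oxy)-7-methylidene-15,17-dinorlabd-12-en-14-ol
Conditions: i-Bu2AlH, CH2Cl2, −78 °C
Reagents that add atoms: none
Why: i-Bu2AlH reduction of the conjugated ester should give the (E)-allylic alcohol without touching alkenes or the silyl ether.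

Step 10
Reactants: 10 (12E)-18-(TBDPS-oxy)-7-methylidene-15,17-dinorlabd-12-en-14-ol
Product: 11 (12E)-18-(TBDPS-oxy)-7-methylidene-15,17-dinorlabd-12-en-14-yl hex-5-enoate
Conditions: hex-5-enoyl chloride, pyridine, DMAP (cat.), CH2Cl2, 0 °C
Reagents that add atoms: hex-5-enoyl chloride, C=CCCCC(=O)Cl
Why: Acylation of the primary allylic alcohol gives the allyl ester needed for the Claisen rearrangement.

Step 11
Reactants: 11 (12E)-18-(TBDPS-oxy)-7-methylidene-15,17-dinorlabd-12-en-14-yl hex-5-enoate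
Product: 13 (2S,3S)-2-(but-3-en-1-yl)-3-(D1CH2)-4-methylpent-4-enoic acid, via boron ketene acetal 12 (not isolated)
Conditions: (4S,5S)-2-bromo-1,3-bis{[3,5-bis(trifluoromethyl)phenyl]sulfonyl}-4,5-diphenyl-1,3,2-diazaborolidine, i-Pr2NEt, CH2Cl2, −78 °C, then −20 °C; aqueous work-up
Reagents that add atoms: none
Why: Enantioselective ester-enolate (Ireland-type) Claisen rearrangement: the (Z)-O-boron enolate should rearrange through a chair transition state with both substituents equatorial to the syn acid, setting both future ring stereocentres, with the absolute sense controlled by the chiral boron reagent because the substrate stereocentres are remote.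

Step 12
Reactants: 13 (2S,3S)-2-(but-3-en-1-yl)-3-(D1CH2)-4-methylpent-4-enoic acid
Product: 14 (1S,2S)-2-(D1CH2)-3-methylcyclohex-3-ene-1-carboxylic acid
Conditions: second-generation Grubbs catalyst RuCl2(=CHPh)(PCy3)(H2IMes) (5 mol %), CH2Cl2, 40 °C
Reagents that add atoms: none
Why: Ring-closing metathesis between the monosubstituted alkene and the isopropenyl group should close the cis-disubstituted trisubstituted cyclohexene; the hindered decalin methylidene should not compete and no stereocentre is touched.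

Step 13
Reactants: 14 (1S,2S)-2-(D1CH2)-3-methylcyclohex-3-ene-1-carboxylic acid
Product: 15 [(1S,2S)-2-(D1CH2)-3-methylcyclohex-3-en-1-yl]methanol
Conditions: LiAlH4, THF, 0 °C → 25 °C
Reagents that add atoms: none
Why: LiAlH4 reduction of the acid to the primary alcohol leaves alkenes and the silyl ether alone.

Step 14
Reactants: 15 [(1S,2S)-2-(D1CH2)-3-methylcyclohex-3-en-1-yl]methanol
Product: 16 (1S,2S)-2-(D1CH2)-3-methylcyclohex-3-ene-1-carbaldehyde
Conditions: Dess–Martin periodinane, NaHCO3, CH2Cl2, 0 °C → 25 °C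
Reagents that add atoms: none
Why: Buffered Dess–Martin oxidation should give the aldehyde without epimerising the α-stereocentre.

Step 15
Reactants: 16 (1S,2S)-2-(D1CH2)-3-methylcyclohex-3-ene-1-carbaldehyde
Product: 17 (5S,6S)-6-(D1CH2)-5-ethynyl-1-methylcyclohex-1-ene
Conditions: dimethyl (1-diazo-2-oxopropyl)phosphonate, K2CO3, MeOH, 0 °C → 25 °C
Reagents that add atoms: dimethyl (1-diazo-2-oxopropyl)phosphonate, CC(=O)C(=[N+]=[N-])P(=O)(OC)OC
Why: Seyferth–Gilbert homologation with the Ohira–Bestmann reagent adds one carbon to give the terminal alkyne, and the mild carbonate base at low temperature should keep the α-stereocentre.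

Step 16
Reactants: 17 (5S,6S)-6-(D1CH2)-5-ethynyl-1-methylcyclohex-1-ene
Product: 19 (5S,6S)-6-(D1CH2)-5-[(1E)-1-iodoprop-1-en-2-yl]-1-methylcyclohex-1-ene, via alkenylalane 18 (not isolated)
Conditions: Me3Al, Cp2ZrCl2 (0.3 equiv), CH2Cl2, 0 °C → 25 °C; then I2, THF, −30 °C
Reagents that add atoms: trimethylaluminium, C[Al](C)C; iodine, II
Why: Zirconium-catalysed syn-carboalumination of the terminal alkyne (Negishi) followed by iodinolysis with retention should give the (E)-alkenyl iodide with the new methyl on the internal carbon; the other alkenes are inert to these conditions.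

Step 17
Reactants: 20 geranyl acetate
Product: 21 (2E,6E)-8-hydroxy-3,7-dimethylocta-2,6-dien-1-yl acetate
Conditions: SeO2 (cat.), t-BuOOH, salicylic acid (cat.), CH2Cl2, 25 °C
Reagents that add atoms: tert-butyl hydroperoxide, CC(C)(C)OO
Why: SeO2-catalysed allylic oxidation (ene reaction then 2,3-shift) should hydroxylate the (E)-methyl of the terminal trisubstituted alkene selectively.

Step 18
Reactants: 21 (2E,6E)-8-hydroxy-3,7-dimethylocta-2,6-dien-1-yl acetate
Product: 22 (2E)-5-[(2R,3R)-3-(hydroxymethyl)-3-methyloxiran-2-yl]-3-methylpent-2-en-1-yl acetate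
Conditions: Ti(OiPr)4 (cat.), D-(−)-diethyl tartrate (cat.), t-BuOOH, 4 Å molecular sieves, CH2Cl2, −20 °C
Reagents that add atoms: tert-butyl hydroperoxide, CC(C)(C)OO
Why: Sharpless asymmetric epoxidation of the allylic alcohol with D-(−)-diethyl tartrate should give the (2R,3R)-oxirane, the enantiomer needed for the ent series; the undirected allylic acetate alkene stays.

Step 19
Reactants: 22 (2E)-5-[(2R,3R)-3-(hydroxymethyl)-3-methyloxiran-2-yl]-3-methylpent-2-en-1-yl acetate
Product: 23 (2E)-5-[(2R,3R)-3-(TBDPS-oxymethyl)-3-methyloxiran-2-yl]-3-methylpent-2-en-1-yl acetate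
Conditions: t-BuPh2SiCl, imidazole, DMF, 25 °C
Reagents that add atoms: tert-butyl(chloro)diphenylsilane, CC(C)(C)[Si](Cl)(c1ccccc1)c1ccccc1
Why: Silylation of the epoxy alcohol gives a weakly Lewis-basic ether that should survive the cyclisation and all later steps.

Step 20
Reactants: 23 (2E)-5-[(2R,3R)-3-(TBDPS-oxymethyl)-3-methyloxiran-2-yl]-3-methylpent-2-en-1-yl acetate
Product: 24 (2E)-5-[(2R,3R)-3-(TBDPS-oxymethyl)-3-methyloxiran-2-yl]-3-methylpent-2-en-1-ol
Conditions: K2CO3, MeOH, 0 °C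
Reagents that add atoms: none
Why: Methanolysis of the acetate; the oxirane and silyl ether are stable to carbonate in methanol at this temperature.

Step 21
Reactants: 24 (2E)-5-[(2R,3R)-3-(TBDPS-oxymethyl)-3-methyloxiran-2-yl]-3-methylpent-2-en-1-ol
Product: 25 (2E)-1-bromo-5-[(2R,3R)-3-(TBDPS-oxymethyl)-3-methyloxiran-2-yl]-3-methylpent-2-ene
Conditions: CBr4, PPh3, 2,6-lutidine, CH2Cl2, −20 °C
Reagents that add atoms: tetrabromomethane, BrC(Br)(Br)Br
Why: Appel bromination of the primary allylic alcohol under buffered neutral conditions should spare the oxirane.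

Step 22
Reactants: 25 (2E)-1-bromo-5-[(2R,3R)-3-(TBDPS-oxymethyl)-3-methyloxiran-2-yl]-3-methylpent-2-ene
Product: 26 methyl (6E)-9-[(2R,3R)-3-(TBDPS-oxymethyl)-3-methyloxiran-2-yl]-7-methyl-3-oxonon-6-enoate
Conditions: methyl acetoacetate, NaH, then n-BuLi, THF, 0 °C; then 25, 0 °C
Reagents that add atoms: methyl acetoacetate, COC(=O)CC(C)=O
Why: γ-Alkylation of the acetoacetate dianion by the allylic bromide (SN2) forms the C6–C7 bond; the hindered trisubstituted oxirane should not be opened at 0 °C.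

Step 23
Reactants: 26 methyl (6E)-9-[(2R,3R)-3-(TBDPS-oxymethyl)-3-methyloxiran-2-yl]-7-methyl-3-oxonon-6-enoate
Product: 27 methyl (2Z,6E)-9-[(2R,3R)-3-(TBDPS-oxymethyl)-3-methyloxiran-2-yl]-7-methyl-3-(trifluoromethylsulfonyloxy)nona-2,6-dienoate
Conditions: NaH, THF, 0 °C; then PhNTf2, 0 °C → 25 °C
Reagents that add atoms: N-phenylbis(trifluoromethanesulfonimide), O=S(=O)(N(c1ccccc1)S(=O)(=O)C(F)(F)F)C(F)(F)F
Why: O-Sulfonylation of the chelated sodium enolate of the β-keto ester should give the (Z)-enol triflate (triflate cis to the ester).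

Step 24
Reactants: 27 methyl (2Z,6E)-9-[(2R,3R)-3-(TBDPS-oxymethyl)-3-methyloxiran-2-yl]-7-methyl-3-(trifluoromethylsulfonyloxy)nona-2,6-dienoate
Product: 28 methyl (2Z,6E)-9-[(2R,3R)-3-(TBDPS-oxymethyl)-3-methyloxiran-2-yl]-7-methyl-3-[(trimethylsilyl)methyl]nona-2,6-dienoate
Conditions: Me3SiCH2MgCl, Pd(PPh3)4 (5 mol %), THF, 0 °C → 25 °C
Reagents that add atoms: (trimethylsilyl)methylmagnesium chloride, C[Si](C)(C)C[Mg]Cl
Why: Kumada-type cross-coupling of the enol triflate proceeds with retention of alkene geometry and places CH2SiMe3 on C8 cis to the ester carbon, the geometry that leads to an equatorial C9 substituent; the hindered Grignard reagent should not attack the ester or oxirane.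

Step 25
Reactants: 28 methyl (2Z,6E)-9-[(2R,3R)-3-(TBDPS-oxymethyl)-3-methyloxiran-2-yl]-7-methyl-3-[(trimethylsilyl)methyl]nona-2,6-dienoate
Product: 29 methyl (3R,4S,5S,9R,10R)-18-(TBDPS-oxy)-3-hydroxy-12,13,14,15,16-pentanorlabd-8(17)-en-11-oate (ent series)
Conditions: MeAlCl2 (2.5 equiv), CH2Cl2, −90 °C → −78 °C
Reagents that add atoms: none
Why: MeAlCl2 coordinates the oxirane oxygen and the C3–C4 oxirane opens at the tertiary C4 in concert with attack of the (E)-C5=C10 alkene, the tertiary C10 cation is captured by C9 of the silyl-substituted enoate, and the β-silyl cation at C8 loses Me3Si (as Me3SiCl) to give the exocyclic C8=C17 methylidene, the whole cascade being driven by release of oxirane strain. The closest known reaction type is the Lewis-acid-induced epoxy-polyene cyclisation with (silyloxymethyl)oxirane initiators and allylsilane terminators, as used for 8(17)-labdenes. Ring A closes 6-endo by forming C4–C5 and ring B closes 6-endo by forming C9–C10, both through chair-like transition states. C3 keeps the configuration set by the Sharpless epoxidation and C4 is set by inversion (anti attack on the oxirane), so the (E)-CH2OSi group ends equatorial and the methyl axial; C5 and C10 become trans because addition across the (E)-C5=C10 bond is antiperiplanar (Stork–Eschenmoser), and C9 takes the equatorial ester because C7 and the ester carbon are trans on the C8=C9 bond. The step needs bicyclisation in preference to proton loss or chloride capture at C10, which the low temperature and the pre-organised silyl-activated terminator should secure, and it needs a single alkene regioisomer, which the silicon atom guarantees. The absolute configuration of all five stereocentres follows from the (2R,3R)-oxirane.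

Step 26
Reactants: 29 methyl (3R,4S,5S,9R,10R)-18-(TBDPS-oxy)-3-hydroxy-12,13,14,15,16-pentanorlabd-8(17)-en-11-oate (ent series)
Product: 30 methyl (3R,4S,5S,9R,10R)-18-(TBDPS-oxy)-3-(imidazol-1-ylcarbothioyloxy)-12,13,14,15,16-pentanorlabd-8(17)-en-11-oate
Conditions: 1,1′-thiocarbonyldiimidazole, DMAP, ClCH2CH2Cl, 70 °C
Reagents that add atoms: 1,1′-thiocarbonyldiimidazole, S=C(n1ccnc1)n1ccnc1
Why: Thioacylation of the equatorial C3 alcohol under neutral conditions (no base that could move the β,γ-alkene into conjugation) is the first half of a Barton–McCombie deoxygenation.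

Step 27
Reactants: 30 methyl (3R,4S,5S,9R,10R)-18-(TBDPS-oxy)-3-(imidazol-1-ylcarbothioyloxy)-12,13,14,15,16-pentanorlabd-8(17)-en-11-oate
Product: 31 methyl (4S,5S,9R,10R)-18-(TBDPS-oxy)-12,13,14,15,16-pentanorlabd-8(17)-en-11-oate
Conditions: n-Bu3SnH, AIBN (cat.), toluene, 100 °C
Reagents that add atoms: none
Why: Barton–McCombie radical deoxygenation; the secondary C3 radical has no alkene within reach and should simply be reduced by the stannane.

Step 28
Reactants: 31 methyl (4S,5S,9R,10R)-18-(TBDPS-oxy)-12,13,14,15,16-pentanorlabd-8(17)-en-11-oate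
Product: 32 (4S,5S,9R,10R)-18-(TBDPS-oxy)-12,13,14,15,16-pentanorlabd-8(17)-en-11-ol
Conditions: LiAlH4, Et2O, 0 °C
Reagents that add atoms: none
Why: LiAlH4 reduction of the ester to the C11 primary alcohol, fast enough at 0 °C that C9 should not epimerise.

Step 29
Reactants: 32 (4S,5S,9R,10R)-18-(TBDPS-oxy)-12,13,14,15,16-pentanorlabd-8(17)-en-11-ol
Product: 33 (4S,5S,9R,10R)-18-(TBDPS-oxy)-11-iodo-12,13,14,15,16-pentanorlabd-8(17)-ene
Conditions: I2, PPh3, imidazole, CH2Cl2, 0 °C → 25 °C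
Reagents that add atoms: iodine, II
Why: Appel-type iodination of the primary alcohol under neutral conditions leaves the homoallylic exocyclic alkene untouched.

Step 30
Reactants: 33 (4S,5S,9R,10R)-18-(TBDPS-oxy)-11-iodo-12,13,14,15,16-pentanorlabd-8(17)-ene; 19 (5S,6S)-6-(D1CH2)-5-[(1E)-1-iodoprop-1-en-2-yl]-1-methylcyclohex-1-ene
Product: 35 18,18′-bis-O-TBDPS ether of diol 36, via alkylzinc iodide 34 (not isolated)
Conditions: Zn dust (activated with BrCH2CH2Br and Me3SiCl), N,N-dimethylacetamide, 45 °C; then 19, Pd(dppf)Cl2 (5 mol %), THF, 50 °C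
Reagents that add atoms: none
Why: Negishi sp3–sp2 cross-coupling (zinc insertion into the primary C–I bond, transmetalation, reductive elimination) forms the C11–C12 bond with retention of the (E)-alkene, and both fragments keep their stereocentres.

Step 31
Reactants: 35 18,18′-bis-O-TBDPS ether of diol 36
Product: 36 18,18′-diol corresponding to the target (both CO2H replaced by CH2OH)
Conditions: n-Bu4NF, THF, 50 °C
Reagents that add atoms: none
Why: Fluoride cleavage of both silyl ethers in one operation.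

Step 32
Reactants: 36 18,18′-diol corresponding to the target
Product: 37 18,18′-dialdehyde corresponding to the target
Conditions: Dess–Martin periodinane, NaHCO3, CH2Cl2, 25 °C
Reagents that add atoms: none
Why: Dess–Martin oxidation of both neopentyl alcohols; the aldehydes have no α-hydrogen, so no stereocentre can be lost.

Step 33
Reactants: 37 18,18′-dialdehyde corresponding to the target
Product: 38 target diacid CNP0240573.1
Conditions: NaClO2, NaH2PO4, 2-methylbut-2-ene, t-BuOH/H2O, 0 °C → 25 °C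
Reagents that add atoms: sodium chlorite, [Na+].[O-]Cl=O
Why: Pinnick oxidation of both aldehydes to the acids, with 2-methylbut-2-ene scavenging hypochlorous acid so that the four alkenes should survive.

## Compound list

1 | (−)-levopimaric acid, abieta-8(14),12-dien-18-oic acid | CC(C)C1=CC[C@H]2C(=C1)CC[C@@H]3[C@]2(C)CCC[C@@]3(C)C(=O)O | starting material
2 | levopimarol, abieta-8(14),12-dien-18-ol (configuration as in 1) | CC(C)C1=CC[C@H]2C(=C1)CC[C@@H]3[C@]2(C)CCC[C@@]3(C)CO | intermediate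
3 | 18-O-TBDPS-levopimarol | CC(C)C1=CC[C@H]2C(=C1)CC[C@@H]3[C@]2(C)CCC[C@@]3(C)CO[Si](c4ccccc4)(c4ccccc4)C(C)(C)C | intermediate
4 | 18-(TBDPS-oxy)-8-oxo-13,14,15,16,17-pentanorlabdan-12-al (C4, C5, C9, C10 as in 1) | O=CC[C@H]1C(=O)CC[C@@H]2[C@]1(C)CCC[C@@]2(C)CO[Si](c3ccccc3)(c3ccccc3)C(C)(C)C | intermediate
5 | ethyl (12E)-18-(TBDPS-oxy)-8-oxo-15,17-dinorlabd-12-en-14-oate | CCOC(=O)/C(C)=C/C[C@H]1C(=O)CC[C@@H]2[C@]1(C)CCC[C@@]2(C)CO[Si](c3ccccc3)(c3ccccc3)C(C)(C)C | intermediate
6 | ethyl (12E)-18-(TBDPS-oxy)-7-methylidene-8-oxo-15,17-dinorlabd-12-en-14-oate | CCOC(=O)/C(C)=C/C[C@H]1C(=O)C(=C)C[C@@H]2[C@]1(C)CCC[C@@]2(C)CO[Si](c3ccccc3)(c3ccccc3)C(C)(C)C | intermediate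
7 | ethyl (12E)-18-(TBDPS-oxy)-8-hydroxy-7-methylidene-15,17-dinorlabd-12-en-14-oate (both C8 epimers, C8 left undefined) | CCOC(=O)/C(C)=C/C[C@H]1C(O)C(=C)C[C@@H]2[C@]1(C)CCC[C@@]2(C)CO[Si](c3ccccc3)(c3ccccc3)C(C)(C)C | intermediate
8 | ethyl (12E)-18-(TBDPS-oxy)-8-(methoxycarbonyloxy)-7-methylidene-15,17-dinorlabd-12-en-14-oate (both C8 epimers) | CCOC(=O)/C(C)=C/C[C@H]1C(OC(=O)OC)C(=C)C[C@@H]2[C@]1(C)CCC[C@@]2(C)CO[Si](c3ccccc3)(c3ccccc3)C(C)(C)C | intermediate
9 | ethyl (12E)-18-(TBDPS-oxy)-7-methylidene-15,17-dinorlabd-12-en-14-oate | CCOC(=O)/C(C)=C/C[C@H]1CC(=C)C[C@@H]2[C@]1(C)CCC[C@@]2(C)CO[Si](c3ccccc3)(c3ccccc3)C(C)(C)C | intermediate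
10 | (12E)-18-(TBDPS-oxy)-7-methylidene-15,17-dinorlabd-12-en-14-ol | OC/C(C)=C/C[C@H]1CC(=C)C[C@@H]2[C@]1(C)CCC[C@@]2(C)CO[Si](c3ccccc3)(c3ccccc3)C(C)(C)C | intermediate
11 | (12E)-18-(TBDPS-oxy)-7-methylidene-15,17-dinorlabd-12-en-14-yl hex-5-enoate | C=CCCCC(=O)OC/C(C)=C/C[C@H]1CC(=C)C[C@@H]2[C@]1(C)CCC[C@@]2(C)CO[Si](c3ccccc3)(c3ccccc3)C(C)(C)C | intermediate
12 | (Z)-O-boryl ketene acetal of 11 with the (4S,5S)-1,3-bis(arylsulfonyl)-4,5-diphenyl-1,3,2-diazaborolidin-2-yl group on oxygen | C=CCC/C=C(\OB1N(S(=O)(=O)c2cc(C(F)(F)F)cc(C(F)(F)F)c2)[C@@H](c2ccccc2)[C@H](c2ccccc2)N1S(=O)(=O)c1cc(C(F)(F)F)cc(C(F)(F)F)c1)OC/C(C)=C/C[C@H]1CC(=C)C[C@@H]2[C@]1(C)CCC[C@@]2(C)CO[Si](c3ccccc3)(c3ccccc3)C(C)(C)C | intermediate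
13 | (2S,3S)-2-(but-3-en-1-yl)-3-(D1CH2)-4-methylpent-4-enoic acid | C=C1C[C@H](C[C@H](C(C)=C)[C@H](CCC=C)C(=O)O)[C@@]2(C)CCC[C@@](C)(CO[Si](c3ccccc3)(c3ccccc3)C(C)(C)C)[C@@H]2C1 | intermediate
14 | (1S,2S)-2-(D1CH2)-3-methylcyclohex-3-ene-1-carboxylic acid (cis) | C=C1C[C@H](C[C@@H]2C(C)=CCC[C@@H]2C(=O)O)[C@@]2(C)CCC[C@@](C)(CO[Si](c3ccccc3)(c3ccccc3)C(C)(C)C)[C@@H]2C1 | intermediate
15 | [(1S,2S)-2-(D1CH2)-3-methylcyclohex-3-en-1-yl]methanol | C=C1C[C@H](C[C@@H]2C(C)=CCC[C@@H]2CO)[C@@]2(C)CCC[C@@](C)(CO[Si](c3ccccc3)(c3ccccc3)C(C)(C)C)[C@@H]2C1 | intermediate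
16 | (1S,2S)-2-(D1CH2)-3-methylcyclohex-3-ene-1-carbaldehyde | C=C1C[C@H](C[C@@H]2C(C)=CCC[C@@H]2C=O)[C@@]2(C)CCC[C@@](C)(CO[Si](c3ccccc3)(c3ccccc3)C(C)(C)C)[C@@H]2C1 | intermediate
17 | (5S,6S)-6-(D1CH2)-5-ethynyl-1-methylcyclohex-1-ene | C=C1C[C@H](C[C@@H]2C(C)=CCC[C@@H]2C#C)[C@@]2(C)CCC[C@@](C)(CO[Si](c3ccccc3)(c3ccccc3)C(C)(C)C)[C@@H]2C1 | intermediate
18 | dimethyl{(1E)-2-[(1S,2S)-2-(D1CH2)-3-methylcyclohex-3-en-1-yl]prop-1-en-1-yl}alumane | C=C1C[C@H](C[C@@H]2C(C)=CCC[C@@H]2/C(C)=C/[Al](C)C)[C@@]2(C)CCC[C@@](C)(CO[Si](c3ccccc3)(c3ccccc3)C(C)(C)C)[C@@H]2C1 | intermediate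
19 | (5S,6S)-6-(D1CH2)-5-[(1E)-1-iodoprop-1-en-2-yl]-1-methylcyclohex-1-ene | C=C1C[C@H](C[C@@H]2C(C)=CCC[C@@H]2/C(C)=C/I)[C@@]2(C)CCC[C@@](C)(CO[Si](c3ccccc3)(c3ccccc3)C(C)(C)C)[C@@H]2C1 | intermediate
20 | geranyl acetate | CC(C)=CCC/C(C)=C/COC(C)=O | starting material
21 | (2E,6E)-8-hydroxy-3,7-dimethylocta-2,6-dien-1-yl acetate | CC(=O)OC/C=C(C)/CC/C=C(C)/CO | intermediate
22 | (2E)-5-[(2R,3R)-3-(hydroxymethyl)-3-methyloxiran-2-yl]-3-methylpent-2-en-1-yl acetate | CC(=O)OC/C=C(C)/CC[C@H]1O[C@]1(C)CO | intermediate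
23 | (2E)-5-[(2R,3R)-3-(TBDPS-oxymethyl)-3-methyloxiran-2-yl]-3-methylpent-2-en-1-yl acetate | CC(=O)OC/C=C(C)/CC[C@H]1O[C@]1(C)CO[Si](c2ccccc2)(c2ccccc2)C(C)(C)C | intermediate
24 | (2E)-5-[(2R,3R)-3-(TBDPS-oxymethyl)-3-methyloxiran-2-yl]-3-methylpent-2-en-1-ol | OC/C=C(C)/CC[C@H]1O[C@]1(C)CO[Si](c2ccccc2)(c2ccccc2)C(C)(C)C | intermediate
25 | (2E)-1-bromo-5-[(2R,3R)-3-(TBDPS-oxymethyl)-3-methyloxiran-2-yl]-3-methylpent-2-ene | BrC/C=C(C)/CC[C@H]1O[C@]1(C)CO[Si](c2ccccc2)(c2ccccc2)C(C)(C)C | intermediate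
26 | methyl (6E)-9-[(2R,3R)-3-(TBDPS-oxymethyl)-3-methyloxiran-2-yl]-7-methyl-3-oxonon-6-enoate | COC(=O)CC(=O)CC/C=C(C)/CC[C@H]1O[C@]1(C)CO[Si](c2ccccc2)(c2ccccc2)C(C)(C)C | intermediate
27 | methyl (2Z,6E)-9-[(2R,3R)-3-(TBDPS-oxymethyl)-3-methyloxiran-2-yl]-7-methyl-3-(trifluoromethylsulfonyloxy)nona-2,6-dienoate | COC(=O)/C=C(\OS(=O)(=O)C(F)(F)F)CC/C=C(C)/CC[C@H]1O[C@]1(C)CO[Si](c2ccccc2)(c2ccccc2)C(C)(C)C | intermediate
28 | methyl (2Z,6E)-9-[(2R,3R)-3-(TBDPS-oxymethyl)-3-methyloxiran-2-yl]-7-methyl-3-[(trimethylsilyl)methyl]nona-2,6-dienoate | COC(=O)/C=C(\C[Si](C)(C)C)CC/C=C(C)/CC[C@H]1O[C@]1(C)CO[Si](c2ccccc2)(c2ccccc2)C(C)(C)C | intermediate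
29 | methyl (3R,4S,5S,9R,10R)-18-(TBDPS-oxy)-3-hydroxy-12,13,14,15,16-pentanorlabd-8(17)-en-11-oate (ent series; 3-OH, C18 and C9 ester equatorial, 4-CH3 axial and cis to 10-CH3) | COC(=O)[C@@H]1C(=C)CC[C@H]2[C@@]1(C)CC[C@@H](O)[C@]2(C)CO[Si](c3ccccc3)(c3ccccc3)C(C)(C)C | intermediate
30 | methyl (3R,4S,5S,9R,10R)-18-(TBDPS-oxy)-3-(imidazol-1-ylcarbothioyloxy)-12,13,14,15,16-pentanorlabd-8(17)-en-11-oate | COC(=O)[C@@H]1C(=C)CC[C@H]2[C@@]1(C)CC[C@@H](OC(=S)n3ccnc3)[C@]2(C)CO[Si](c3ccccc3)(c3ccccc3)C(C)(C)C | intermediate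
31 | methyl (4S,5S,9R,10R)-18-(TBDPS-oxy)-12,13,14,15,16-pentanorlabd-8(17)-en-11-oate | COC(=O)[C@@H]1C(=C)CC[C@H]2[C@@]1(C)CCC[C@]2(C)CO[Si](c3ccccc3)(c3ccccc3)C(C)(C)C | intermediate
32 | (4S,5S,9R,10R)-18-(TBDPS-oxy)-12,13,14,15,16-pentanorlabd-8(17)-en-11-ol | OC[C@@H]1C(=C)CC[C@H]2[C@@]1(C)CCC[C@]2(C)CO[Si](c3ccccc3)(c3ccccc3)C(C)(C)C | intermediate
33 | (4S,5S,9R,10R)-18-(TBDPS-oxy)-11-iodo-12,13,14,15,16-pentanorlabd-8(17)-ene | IC[C@@H]1C(=C)CC[C@H]2[C@@]1(C)CCC[C@]2(C)CO[Si](c3ccccc3)(c3ccccc3)C(C)(C)C | intermediate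
34 | alkylzinc iodide from 33 (zinc on C11) | I[Zn]C[C@@H]1C(=C)CC[C@H]2[C@@]1(C)CCC[C@]2(C)CO[Si](c3ccccc3)(c3ccccc3)C(C)(C)C | intermediate
35 | 18,18′-bis-O-TBDPS ether of diol 36 (central ring 1S,6S cis; side-chain alkene E) | C=C1C[C@H](C[C@@H]2C(C)=CCC[C@@H]2/C(C)=C/C[C@@H]2C(=C)CC[C@H]3[C@@]2(C)CCC[C@]3(C)CO[Si](c4ccccc4)(c4ccccc4)C(C)(C)C)[C@@]2(C)CCC[C@@](C)(CO[Si](c4ccccc4)(c4ccccc4)C(C)(C)C)[C@@H]2C1 | intermediate
36 | 18,18′-diol corresponding to the target (both CO2H replaced by CH2OH) | C=C1C[C@H](C[C@@H]2C(C)=CCC[C@@H]2/C(C)=C/C[C@@H]2C(=C)CC[C@H]3[C@@]2(C)CCC[C@]3(C)CO)[C@@]2(C)CCC[C@@](C)(CO)[C@@H]2C1 | intermediate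
37 | 18,18′-dialdehyde corresponding to the target | C=C1C[C@H](C[C@@H]2C(C)=CCC[C@@H]2/C(C)=C/C[C@@H]2C(=C)CC[C@H]3[C@@]2(C)CCC[C@]3(C)C=O)[C@@]2(C)CCC[C@@](C)(C=O)[C@@H]2C1 | intermediate
38 | target diacid CNP0240573.1 | C=C1C[C@H](C[C@@H]2C(C)=CCC[C@@H]2/C(C)=C/C[C@@H]2C(=C)CC[C@H]3[C@@]2(C)CCC[C@]3(C)C(=O)O)[C@@]2(C)CCC[C@@](C)(C(=O)O)[C@@H]2C1 | target

## Step count and risks

Total step count: 33. Longest linear sequence: 20 steps (steps 1–16, then 30–33); the second branch (steps 17–29) joins at step 30.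

Steps most likely to fail:

**Step 25 (cationic bicyclisation).** The cascade may stop after ring A, by proton loss or chloride capture at the C10 cation, because the ester-conjugated allylsilane is a weak π-nucleophile. The oxirane may also rearrange by hydride shift instead of ionising, because the CH2OSi group retards C4–O cleavage. Fallback: setting out from 28, the ester would first be reduced (i-Bu2AlH) to (2Z,6E)-9-[(2R,3R)-3-(TBDPS-oxymethyl)-3-methyloxiran-2-yl]-7-methyl-3-[(trimethylsilyl)methyl]nona-2,6-dien-1-ol F1, which would be silylated (t-BuMe2SiCl, imidazole) to its tert-butyldimethylsilyl ether F2. MeAlCl2 cyclisation of this isolated, more nucleophilic allylsilane should give the bicyclic 11-silyloxy 3-alcohol F3. Thioacylation to the imidazolide F4, n-Bu3SnH reduction to the 3-deoxy compound F5 and selective removal of the primary tert-butyldimethylsilyl group (pyridinium p-toluenesulfonate, MeOH; the TBDPS ether stays) would return to the route at 32.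

**Step 11 (enantioselective Claisen rearrangement).** Enolisation may be incomplete or give the wrong enolate geometry, and facial discrimination rests on the reagent alone, so a mixture of the four stereoisomers could result. Fallback: setting out from 10, MnO2 oxidation would give the enal (12E)-18-(TBDPS-oxy)-7-methylidene-15,17-dinorlabd-12-en-14-al F6, and Wittig methylenation (Ph3P=CH2) the diene (12E)-18-(TBDPS-oxy)-7-methylidene-17-norlabda-12,14-diene F7. An iminium-catalysed asymmetric Diels–Alder reaction of F7 with acrolein (chiral imidazolidinone salt) would then build the cyclohexene and both stereocentres in one cycloaddition (C12 bonding to the α-carbon of acrolein, endo) and arrive directly at the aldehyde 16. The regiochemistry relies on the 1-alkyl substituent of the diene outweighing its 2-methyl group and would have to be checked.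

**Step 30 (fragment union).** Zinc insertion into the β-branched primary iodide may be slow, and protodemetalation or homocoupling of the precious fragments may compete with transmetalation. Fallback: setting out from 33, iodine–lithium exchange (t-BuLi, Et2O, −78 °C) and trapping with B-methoxy-9-borabicyclo[3.3.1]nonane would give the lithium alkyl(methoxy)borate F8, which would be joined to 19 by a B-alkyl Suzuki–Miyaura coupling (Pd(dppf)Cl2, aqueous K3PO4, DMF) to come back to the route at 35.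

## Further compounds

F1 | step 25 | (2Z,6E)-9-[(2R,3R)-3-(TBDPS-oxymethyl)-3-methyloxiran-2-yl]-7-methyl-3-[(trimethylsilyl)methyl]nona-2,6-dien-1-ol | OC/C=C(\C[Si](C)(C)C)CC/C=C(C)/CC[C@H]1O[C@]1(C)CO[Si](c2ccccc2)(c2ccccc2)C(C)(C)C
F2 | step 25 | tert-butyldimethylsilyl ether of F1 | CC(C)(C)[Si](C)(C)OC/C=C(\C[Si](C)(C)C)CC/C=C(C)/CC[C@H]1O[C@]1(C)CO[Si](c2ccccc2)(c2ccccc2)C(C)(C)C
F3 | step 25 | ent-series 11-(tert-butyldimethylsilyloxy)-18-(TBDPS-oxy)-12,13,14,15,16-pentanorlabd-8(17)-en-3-ol (configuration as in 29) | CC(C)(C)[Si](C)(C)OC[C@@H]1C(=C)CC[C@H]2[C@@]1(C)CC[C@@H](O)[C@]2(C)CO[Si](c3ccccc3)(c3ccccc3)C(C)(C)C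
F4 | step 25 | 3-O-(imidazol-1-ylcarbothioyl) derivative of F3 | CC(C)(C)[Si](C)(C)OC[C@@H]1C(=C)CC[C@H]2[C@@]1(C)CC[C@@H](OC(=S)n3ccnc3)[C@]2(C)CO[Si](c3ccccc3)(c3ccccc3)C(C)(C)C
F5 | step 25 | ent-series 11-(tert-butyldimethylsilyloxy)-18-(TBDPS-oxy)-12,13,14,15,16-pentanorlabd-8(17)-ene | CC(C)(C)[Si](C)(C)OC[C@@H]1C(=C)CC[C@H]2[C@@]1(C)CCC[C@]2(C)CO[Si](c3ccccc3)(c3ccccc3)C(C)(C)C
F6 | step 11 | (12E)-18-(TBDPS-oxy)-7-methylidene-15,17-dinorlabd-12-en-14-al | O=C/C(C)=C/C[C@H]1CC(=C)C[C@@H]2[C@]1(C)CCC[C@@]2(C)CO[Si](c3ccccc3)(c3ccccc3)C(C)(C)C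
F7 | step 11 | (12E)-18-(TBDPS-oxy)-7-methylidene-17-norlabda-12,14-diene | C=C/C(C)=C/C[C@H]1CC(=C)C[C@@H]2[C@]1(C)CCC[C@@]2(C)CO[Si](c3ccccc3)(c3ccccc3)C(C)(C)C
F8 | step 30 | lithium B-methoxy-B-alkyl-9-borabicyclo[3.3.1]nonane borate from 33 (boron on C11) | [Li+].CO[B-]1(C[C@@H]2C(=C)CC[C@H]3[C@@]2(C)CCC[C@]3(C)CO[Si](c4ccccc4)(c4ccccc4)C(C)(C)C)C2CCCC1CCC2
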